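Tuesday's flask ends with more E than Saturday's, 73% against 54% of the X charged, and the two differ in their charge of J.

| flask | X | J | remark | time |
|---|---|---|---|---|
| Saturday's | 0.25 M | 36 mM | run made earlier |  |
| Tuesday's | 0.25 M | 80 mM | run made earlier |  |
| larch | 0.25 M | 30 mM |  | 3.0 h |
| maple | 0.25 M | 60 mM |  | 3.0 h |

- Saturday's (time / min: E / %): 30.0: 41; 60.0: 50; 90.0: 52; 120: 54
- Tuesday's (time / min: E / %): 10.0: 35; 25.0: 66; 50.0: 71; 120: 73

(scatter of a reading: 2 percentage points)

- what was read earlier has a scatter of 2 percentage points, one standard deviation

* which of the two there is more of at the end, larch (E / Q)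
* which of the two there is more of at the end, maple (E / Q)
* amount of E at the end, in percent of the X charged, larch
* amount of E at the end, in percent of the X charged, maple

Both runs level off, so I read each last point as the end of the run and count the rest of the X as Q. Dividing [E]/[Q] by [J] then gives 0.0326 mM⁻¹ for Saturday's run and 0.0338 mM⁻¹ for Tuesday's, close together although [J] is about twice as large. Their mean, 0.0332 mM⁻¹, is what I carry: b, a selectivity factor, the end ratio [E]/[Q] per unit of [J]. It is a reading and keeps the readings' scatter.

Taking b as constant and [J] as staying at its charge, the share of E at the end is b[J]/(1+b[J]). The asked 3.0 h is longer than the 120 min of the last readings, so I take larch and maple as finished. My reckoning gives larch 49.9% of E, a tie within the scatter of 2 percentage points, and maple 66.6%.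

The forecast says Q for larch, with 49% of E (45% to 53%), a little below mine. For maple it says E, with 66.5% of E (62% to 70%). Its ground is the ratio of the two plateaus: “That makes E/Q nearly proportional to J”.

Larch gives 46.8% of E against 53.2% of Q, and maple gives 63.8% of E against 36.2% of Q, so the forecast holds on both marks and within both ranges.

    X → G (k = 0.370 min⁻¹)
    J + G → J + E (k = 0.880 L mol⁻¹ min⁻¹)
    G → Q (k = 0.0300 min⁻¹)

G is the fork: its step to E carries [J] and its step to Q does not. With J at 100% of its charge at the end of maple, the step to E is pseudo-first-order in [G]. From the end amounts, [E]/[Q] per unit of [J] comes to 0.0293 mM⁻¹ in larch and 0.0293 mM⁻¹ in maple. Carried to a flask like maple with 15.0 mM of J, my b gives 33.2% of E; that flask ends with 30.5% of E and 69.4% of Q.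

The data are simulated with made-up constants; noise was put on by code.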